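**Retrosynthetic overview**

1. Target 18 ⇐ 5,7-diene alcohol 16 by hydroboration–oxidation of C5=C6, which sets C5–H and C6–OH last, on the face away from the axial C10 and C4 methyl groups.
2. 16 ⇐ tricyclic β-silyl sulfone 15 by fluoride 1,2-elimination; 15 ⇐ triene 14 by an intramolecular Diels–Alder reaction that forms C5–C6 and C9–C10 (ring B).
3. Enabling feature: the C18 oxygen on C4 of ring A and C6 of ring B both flank C5, so a C18–O–SiMe2–C6 link (a six-membered 1,2-oxasilinane across C4–C5) can hold a (Z)-dienylsilane C6–C9 over the C5=C10 alkene of ring A; the C7=C8 alkene of the target is the alkene the cycloaddition leaves behind.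
4. 14 ⇐ silyl ether 10 (ring A vinyl sulfone from methyl 2-oxocyclohexane-1-carboxylate, C4 set by chiral-enamine methylation) + enyne ester 13 (from methyl geranate, which already carries the E-enoate).
5. Ring order: ring A (bought as the cyclohexanone) → ring B together with the temporary oxasilinane (key step) → oxasilinane cleaved in step 12.

Key step: step 11

Numbering used in the text: labdane numbering (decalin C1–C10; side chain C11–C16 with C15 the ester carbon; C17 = methyl on C8; C18 = oxygenated carbon on C4; C19 = methyl on C4; C20 = methyl on C10).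

Assumption: the lithiated valine enamine of step 2 is taken to be methylated on the face that gives the (S)-keto ester under the chelating conditions written; if the face is the other one, the L-valine ester is used in step 1 and nothing else changes.

**Route**

Step 1
Reactants: 1 methyl 2-oxocyclohexane-1-carboxylate; 2 tert-butyl D-valinate
Product: 3 methyl 2-{[(2R)-1-tert-butoxy-3-methyl-1-oxobutan-2-yl]amino}cyclohex-1-ene-1-carboxylate
Conditions: BF3·OEt2 (cat.), benzene, reflux, azeotropic removal of water
Reagents that add atoms: none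
Why: Acid-catalysed condensation of a β-keto ester with a primary amine should give the conjugated, hydrogen-bonded enamine (enamine formation), and the valine stereocenter is not touched.

Step 2
Reactants: 3 methyl 2-{[(2R)-1-tert-butoxy-3-methyl-1-oxobutan-2-yl]amino}cyclohex-1-ene-1-carboxylate
Product: 5 methyl (1S)-1-methyl-2-oxocyclohexane-1-carboxylate, via methylated ketimine 4 (not isolated)
Conditions: LiN(i-Pr)2, toluene/HMPA, −78 °C; MeI, −78 to −50 °C; then 1 M aq. HCl, 0 °C
Reagents that add atoms: iodomethane, CI; water, O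
Why: Auxiliary-controlled alkylation of a chiral lithio-enamine: the lithium is chelated by the valine ester, C-methylation of the aza-enolate should set the quaternary C4 center, and mild acid hydrolysis of the ketimine releases the keto ester and the auxiliary.

Step 3
Reactants: 5 methyl (1S)-1-methyl-2-oxocyclohexane-1-carboxylate
Product: 6 methyl (1S,3RS)-1,3-dimethyl-2-oxocyclohexane-1-carboxylate
Conditions: LiN(i-Pr)2, THF, −78 °C; MeI, −78 to 0 °C
Reagents that add atoms: iodomethane, CI
Why: Enolate alkylation: the only enolizable position is the CH2 next to the ketone on the side away from the quaternary carbon, so methylation should give the future C10 methyl, and the new center is left as a mixture because it becomes sp2 in step 4.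

Step 4
Reactants: 6 methyl (1S,3RS)-1,3-dimethyl-2-oxocyclohexane-1-carboxylate
Product: 7 methyl (1S)-1,3-dimethyl-2-{[(trifluoromethyl)sulfonyl]oxy}cyclohex-2-ene-1-carboxylate
Conditions: KN(SiMe3)2, THF, −78 to 0 °C; PhNTf2, 0 to 25 °C
Reagents that add atoms: N-phenylbis(trifluoromethanesulfonimide), O=S(=O)(N(c1ccccc1)S(=O)(=O)C(F)(F)F)C(F)(F)F
Why: Enol triflate formation: only one enolate can form (the other α-carbon is quaternary), so O-sulfonylation should give the C5=C10 enol triflate as a single regioisomer without touching C4.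

Step 5
Reactants: 7 methyl (1S)-1,3-dimethyl-2-{[(trifluoromethyl)sulfonyl]oxy}cyclohex-2-ene-1-carboxylate
Product: 8 (6R)-6-(hydroxymethyl)-2,6-dimethylcyclohex-1-en-1-yl trifluoromethanesulfonate
Conditions: i-Bu2AlH, CH2Cl2, −78 to 0 °C; aq. KNaC4H4O6
Reagents that add atoms: none
Why: Hydride reduction of the ester to the primary alcohol (C18–OH) by i-Bu2AlH, to which an enol triflate is inert at low temperature; the descriptor changes only because of the priority rules.

Step 6
Reactants: 8 (6R)-6-(hydroxymethyl)-2,6-dimethylcyclohex-1-en-1-yl trifluoromethanesulfonate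
Product: 9 [(1R)-1,3-dimethyl-2-(phenylsulfonyl)cyclohex-2-en-1-yl]methanol
Conditions: PhSO2Na, Pd2(dba)3 (cat.), Xantphos (cat.), n-Bu4NCl, toluene, 100 °C
Reagents that add atoms: sodium benzenesulfinate, [Na+].[O-]S(=O)c1ccccc1
Why: Palladium-catalysed C–S cross-coupling of an alkenyl triflate with a sulfinate salt (oxidative addition, sulfinate transfer, reductive elimination) should give the vinyl sulfone with the double bond in place and the free neopentyl alcohol untouched.

Step 7
Reactants: 9 [(1R)-1,3-dimethyl-2-(phenylsulfonyl)cyclohex-2-en-1-yl]methanol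
Product: 10 {[(1R)-1,3-dimethyl-2-(phenylsulfonyl)cyclohex-2-en-1-yl]methoxy}dimethylsilane
Conditions: Me2SiHCl, Et3N, CH2Cl2, 0 °C; used without chromatography
Reagents that add atoms: chlorodimethylsilane, C[SiH](C)Cl
Why: O-Silylation of the primary alcohol with a chlorosilane and an amine base should give the hydridosilyl ether that carries the tether atom.

Step 8
Reactants: 11 methyl (2E)-3,7-dimethylocta-2,6-dienoate (methyl geranate)
Product: 12 methyl (2E,6E)-3,7-dimethyl-8-oxoocta-2,6-dienoate
Conditions: SeO2, EtOH, reflux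
Reagents that add atoms: selenium dioxide, O=[Se]=O
Why: Riley allylic oxidation (ene reaction, then [2,3]-sigmatropic shift) should attack the E-methyl group of the electron-rich terminal trisubstituted alkene and give the E-enal, while the enoate alkene is deactivated.

Step 9
Reactants: 12 methyl (2E,6E)-3,7-dimethyl-8-oxoocta-2,6-dienoate
Product: 13 methyl (2E,6E)-3,7-dimethylnona-2,6-dien-8-ynoate
Conditions: Me3SiCHN2, LiN(i-Pr)2, THF, −78 to 0 °C
Reagents that add atoms: (trimethylsilyl)diazomethane, C[Si](C)(C)C=[N+]=[N-]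
Why: Colvin-type one-carbon homologation: the lithiated silyl diazomethane adds to the aldehyde faster than to the ester at −78 °C, Peterson elimination and loss of N2 give an alkylidene carbene, and its 1,2-hydrogen shift should give the terminal enyne with the 6E alkene unchanged.

Step 10
Reactants: 10 {[(1R)-1,3-dimethyl-2-(phenylsulfonyl)cyclohex-2-en-1-yl]methoxy}dimethylsilane; 13 methyl (2E,6E)-3,7-dimethylnona-2,6-dien-8-ynoate
Product: 14 methyl (2E,6E,8Z)-9-({[(1R)-1,3-dimethyl-2-(phenylsulfonyl)cyclohex-2-en-1-yl]methoxy}dimethylsilyl)-3,7-dimethylnona-2,6,8-trienoate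
Conditions: [RuCl2(p-cymene)]2 (cat.), CH2Cl2, 45 °C
Reagents that add atoms: none
Why: Ruthenium-catalysed trans-hydrosilylation of a terminal alkyne should put silicon on the terminal carbon (C6) and give the Z-alkenylsilane, and the tetrasubstituted vinyl sulfone and the trisubstituted alkenes should not compete.

Step 11
Reactants: 14 methyl (2E,6E,8Z)-9-({[(1R)-1,3-dimethyl-2-(phenylsulfonyl)cyclohex-2-en-1-yl]methoxy}dimethylsilyl)-3,7-dimethylnona-2,6,8-trienoate
Product: 15 cis-fused tricyclic β-silyl sulfone, (4R,5S,6R,9R,10S)-configured methyl (13E)-6,18-[(dimethylsilanediyl)oxy]-5-(phenylsulfonyl)labda-7,13-dien-15-oate (O–SiMe2 bridge from C18 to C6; PhSO2 on C5 cis to the C10 methyl; C6–Si anti to PhSO2; C9 side chain cis to the C10 methyl)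
Conditions: toluene (0.01 M), BHT (cat.), 180 °C, sealed tube
Reagents that add atoms: none
Why: Thermal, concerted but asynchronous intramolecular [4+2] cycloaddition of the (Z)-1-silyl diene (C6–C9, largest HOMO coefficient at C9 because of the C8 methyl) onto the vinyl sulfone of ring A (C5=C10, largest LUMO coefficient at C10) should form C9–C10 and C5–C6 together; the closest known reaction types are the intramolecular Diels–Alder reaction of trienes joined by a temporary silyl ether tether and the Diels–Alder reactions of vinyl sulfones that are paired with a silyl group as a masked alkyne. Ring B closes as the cyclohexene of the cycloaddition (suprafacial on both components), and the temporary 1,2-oxasilinane closes with it, cis-fused to ring A and to ring B. C10 and C5 are set by addition to the face of the C5=C10 alkene that carries the CH2O arm of C4, because the three-atom C18–O–Si link cannot reach the other face, which also bears the C4 methyl, so the C10 methyl ends cis to the C4 methyl. C9 follows from the 8E geometry of the diene and the forced exo placement of ring A: a silicon on the inside (Z) position of C6 can reach C4 only when C4 points away from the diene, which puts the C10 methyl and the sulfonyl group under the diene and the C9 side chain cis to the C10 methyl, while C6 (silicon anti to the sulfonyl group) is set by the same geometry and is removed again with C5 in step 12. The step therefore needs regio-, facial and exo selectivity, all three secured by the short silicon tether from the C4 hydroxymethyl group and by the Z geometry of the dienylsilane, and the sulfonyl group lowers the LUMO of an otherwise unreactive ring alkene.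

Step 12
Reactants: 15 cis-fused tricyclic β-silyl sulfone
Product: 16 methyl (2E)-5-[(1R,5S,8aS)-5-(hydroxymethyl)-2,5,8a-trimethyl-1,5,6,7,8,8a-hexahydronaphthalen-1-yl]-3-methylpent-2-enoate
Conditions: n-Bu4NF, THF, 0 to 25 °C; aq. NH4Cl; handled under argon
Reagents that add atoms: none
Why: Fluoride-induced 1,2-elimination of a β-silyl sulfone: attack at silicon expels benzenesulfinate from the antiperiplanar C5 position and should give C5=C6 next to C7=C8, and the same reagent cleaves the Si–O bond and frees the C18 hydroxyl; the provisional C5 and C6 centers are removed on purpose, and C4, C9 and C10 are kept.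

Step 13
Reactants: 16 methyl (2E)-5-[(1R,5S,8aS)-5-(hydroxymethyl)-2,5,8a-trimethyl-1,5,6,7,8,8a-hexahydronaphthalen-1-yl]-3-methylpent-2-enoate
Product: 18 methyl (2E)-5-[(1R,4R,4aS,5S,8aS)-4-hydroxy-5-(hydroxymethyl)-2,5,8a-trimethyl-1,4,4a,5,6,7,8,8a-octahydronaphthalen-1-yl]-3-methylpent-2-enoate, via cyclic alkoxyborane 17 (not isolated)
Conditions: BH3·THF (2.5 equiv), THF, 0 °C; then 3 M NaOH, 30% H2O2, 0 °C
Reagents that add atoms: hydrogen peroxide, OO
Why: Hydroboration–oxidation of a homoannular 5,7-diene, as known for steroidal 5,7-dienes: borane is first anchored on the C18 oxygen next to C6, and syn addition across C5=C6 from the face away from the axial C10 and C4 methyl groups should put boron on C6 and hydrogen on C5 (trans ring fusion); oxidation with retention then gives the C6 hydroxyl cis to C5–H, and the electron-poor enoate reacts much more slowly.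

**Compound list**

1 | methyl 2-oxocyclohexane-1-carboxylate | COC(=O)C1CCCCC1=O | starting material
2 | tert-butyl D-valinate | CC(C)[C@@H](N)C(=O)OC(C)(C)C | starting material
3 | methyl 2-{[(2R)-1-tert-butoxy-3-methyl-1-oxobutan-2-yl]amino}cyclohex-1-ene-1-carboxylate | COC(=O)C1=C(N[C@H](C(C)C)C(=O)OC(C)(C)C)CCCC1 | intermediate
4 | methyl (1S)-2-{[(2R)-1-tert-butoxy-3-methyl-1-oxobutan-2-yl]imino}-1-methylcyclohexane-1-carboxylate (methylated ketimine) | COC(=O)[C@@]1(C)CCCCC1=N[C@H](C(C)C)C(=O)OC(C)(C)C | intermediate
5 | methyl (1S)-1-methyl-2-oxocyclohexane-1-carboxylate | COC(=O)[C@@]1(C)CCCCC1=O | intermediate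
6 | methyl (1S,3RS)-1,3-dimethyl-2-oxocyclohexane-1-carboxylate | COC(=O)[C@@]1(C)CCCC(C)C1=O | intermediate
7 | methyl (1S)-1,3-dimethyl-2-{[(trifluoromethyl)sulfonyl]oxy}cyclohex-2-ene-1-carboxylate | COC(=O)[C@@]1(C)CCCC(C)=C1OS(=O)(=O)C(F)(F)F | intermediate
8 | (6R)-6-(hydroxymethyl)-2,6-dimethylcyclohex-1-en-1-yl trifluoromethanesulfonate | OC[C@@]1(C)CCCC(C)=C1OS(=O)(=O)C(F)(F)F | intermediate
9 | [(1R)-1,3-dimethyl-2-(phenylsulfonyl)cyclohex-2-en-1-yl]methanol | OC[C@@]1(C)CCCC(C)=C1S(=O)(=O)c1ccccc1 | intermediate
10 | {[(1R)-1,3-dimethyl-2-(phenylsulfonyl)cyclohex-2-en-1-yl]methoxy}dimethylsilane | C[SiH](C)OC[C@@]1(C)CCCC(C)=C1S(=O)(=O)c1ccccc1 | intermediate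
11 | methyl (2E)-3,7-dimethylocta-2,6-dienoate (methyl geranate) | COC(=O)/C=C(\C)CCC=C(C)C | starting material
12 | methyl (2E,6E)-3,7-dimethyl-8-oxoocta-2,6-dienoate | COC(=O)/C=C(\C)CC/C=C(\C)C=O | intermediate
13 | methyl (2E,6E)-3,7-dimethylnona-2,6-dien-8-ynoate | COC(=O)/C=C(\C)CC/C=C(\C)C#C | intermediate
14 | methyl (2E,6E,8Z)-9-({[(1R)-1,3-dimethyl-2-(phenylsulfonyl)cyclohex-2-en-1-yl]methoxy}dimethylsilyl)-3,7-dimethylnona-2,6,8-trienoate | COC(=O)/C=C(\C)CC/C=C(\C)/C=C\[Si](C)(C)OC[C@@]1(C)CCCC(C)=C1S(=O)(=O)c1ccccc1 | intermediate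
15 | cis-fused tricyclic β-silyl sulfone, (4R,5S,6R,9R,10S)-methyl (13E)-6,18-[(dimethylsilanediyl)oxy]-5-(phenylsulfonyl)labda-7,13-dien-15-oate | COC(=O)/C=C(\C)CC[C@@H]1C(C)=C[C@@H]([Si]3(C)C)[C@@]2(S(=O)(=O)c4ccccc4)[C@@](C)(CO3)CCC[C@@]12C | intermediate
16 | methyl (2E)-5-[(1R,5S,8aS)-5-(hydroxymethyl)-2,5,8a-trimethyl-1,5,6,7,8,8a-hexahydronaphthalen-1-yl]-3-methylpent-2-enoate | COC(=O)/C=C(\C)CC[C@@H]1C(C)=CC=C2[C@@](C)(CO)CCC[C@@]12C | intermediate
17 | cyclic alkoxyborane, C6–BH–O–C18 bridged on the target skeleton (C5–H and C6–B cis, both trans to the C10 methyl) | COC(=O)/C=C(\C)CC[C@@H]1C(C)=C[C@@H]([BH]3)[C@@H]2[C@@](C)(CO3)CCC[C@@]12C | intermediate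
18 | methyl (2E)-5-[(1R,4R,4aS,5S,8aS)-4-hydroxy-5-(hydroxymethyl)-2,5,8a-trimethyl-1,4,4a,5,6,7,8,8a-octahydronaphthalen-1-yl]-3-methylpent-2-enoate (CNP0149445.1) | COC(=O)/C=C(\C)CC[C@@H]1C(C)=C[C@@H](O)[C@@H]2[C@@](C)(CO)CCC[C@@]12C | target

**Step count and risks**

Total step count: 13. Longest linear sequence: 11 steps (steps 1 to 7, then 10 to 13).

Steps most likely to fail:

1. Step 11. The cycloaddition may be too slow at temperatures that the dienyl silyl ether tolerates, because bond formation at C5 creates a fully substituted carbon between two fully substituted neighbours; cleavage of the Si–O link or isomerization of the diene would then take over. Fallback, from 8 and 13, back to the route at 16: ring B is closed by an electrocyclization instead. Hydroboration of 13 with pinacolborane (Cp2ZrHCl cat., CH2Cl2, 25 °C) should give methyl (2E,6E,8E)-3,7-dimethyl-9-(4,4,5,5-tetramethyl-1,3,2-dioxaborolan-2-yl)nona-2,6,8-trienoate F1. Suzuki–Miyaura coupling of F1 with triflate 8 (Pd(PPh3)4 cat., K3PO4, THF/H2O, 50 °C) should give methyl (2E,6E,8E)-9-[(6S)-6-(hydroxymethyl)-2,6-dimethylcyclohex-1-en-1-yl]-3,7-dimethylnona-2,6,8-trienoate F2, which forms the C5–C6 bond. Irradiation of F2 (λ ≥ 300 nm, Et2O, −20 °C, argon) should first isomerize the C6=C7 bond to Z and then close the hexatriene C10=C5–C6=C7–C8=C9 by conrotatory 6π electrocyclization, the ring closure known from previtamin D. Orbital symmetry fixes C9–H and the C10 methyl anti, as in 16. C4 steers the helicity of the triene only weakly in this variant, so 16 would have to be separated from its C9,C10-diastereomer before step 13.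

2. Step 13. The borane may not distinguish well enough between the two trisubstituted double bonds of the diene (boron on C7 instead of C6), or it may begin to reduce the enoate. Fallback, from 16, back to the route at 18: silicon is delivered from the C18 oxygen. Silylation of 16 (Me2SiHCl, Et3N, CH2Cl2, 0 °C) should give methyl (2E)-5-[(1R,5S,8aS)-5-{[(dimethylsilyl)oxy]methyl}-2,5,8a-trimethyl-1,5,6,7,8,8a-hexahydronaphthalen-1-yl]-3-methylpent-2-enoate F3. Intramolecular hydrosilylation of F3 (Pt2[(CH2=CHSiMe2)2O]3 cat., toluene, 60 °C) can place silicon only on C6, because C5 is fully substituted, and should add Si and H syn from the face of the C18 arm to give the trans-fused 1,2-oxasilinane with the C6–SiMe2–O–C18 bridge on the target skeleton F4. Tamao–Fleming oxidation of F4 (30% H2O2, KF, KHCO3, THF/MeOH, 25 °C) replaces C–Si by C–OH with retention and gives 18.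

3. Step 10. The ruthenium-catalysed hydrosilylation of the conjugated enyne may lose its Z selectivity or place silicon on the internal carbon. Fallback, from 9 and 13, back to the route at 14: the Z geometry is set by a semireduction instead. Alcohol 9 with Me2SiCl2 (excess, Et3N, CH2Cl2, 0 °C) should give chloro{[(1R)-1,3-dimethyl-2-(phenylsulfonyl)cyclohex-2-en-1-yl]methoxy}dimethylsilane F5. Coupling of F5 with alkyne 13 (Zn(OTf)2, Et3N, CH2Cl2, 25 °C) should give methyl (2E,6E)-9-({[(1R)-1,3-dimethyl-2-(phenylsulfonyl)cyclohex-2-en-1-yl]methoxy}dimethylsilyl)-3,7-dimethylnona-2,6-dien-8-ynoate F6. Hydroboration of the silylalkyne in F6 with dicyclohexylborane (THF, 0 °C), then protonolysis with acetic acid, adds two hydrogens cis and should give the Z-alkenylsilane 14.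

**Further compounds**

F1 | step 11 | methyl (2E,6E,8E)-3,7-dimethyl-9-(4,4,5,5-tetramethyl-1,3,2-dioxaborolan-2-yl)nona-2,6,8-trienoate | COC(=O)/C=C(\C)CC/C=C(\C)/C=C/B1OC(C)(C)C(C)(C)O1
F2 | step 11 | methyl (2E,6E,8E)-9-[(6S)-6-(hydroxymethyl)-2,6-dimethylcyclohex-1-en-1-yl]-3,7-dimethylnona-2,6,8-trienoate | COC(=O)/C=C(\C)CC/C=C(\C)/C=C/C1=C(C)CCC[C@]1(C)CO
F3 | step 13 | methyl (2E)-5-[(1R,5S,8aS)-5-{[(dimethylsilyl)oxy]methyl}-2,5,8a-trimethyl-1,5,6,7,8,8a-hexahydronaphthalen-1-yl]-3-methylpent-2-enoate | COC(=O)/C=C(\C)CC[C@@H]1C(C)=CC=C2[C@@](C)(CO[SiH](C)C)CCC[C@@]12C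
F4 | step 13 | trans-fused 1,2-oxasilinane with the C6–SiMe2–O–C18 bridge on the target skeleton (C5–H and C6–Si cis, both trans to the C10 methyl) | COC(=O)/C=C(\C)CC[C@@H]1C(C)=C[C@@H]([Si]3(C)C)[C@@H]2[C@@](C)(CO3)CCC[C@@]12C
F5 | step 10 | chloro{[(1R)-1,3-dimethyl-2-(phenylsulfonyl)cyclohex-2-en-1-yl]methoxy}dimethylsilane | C[Si](C)(Cl)OC[C@@]1(C)CCCC(C)=C1S(=O)(=O)c1ccccc1
F6 | step 10 | methyl (2E,6E)-9-({[(1R)-1,3-dimethyl-2-(phenylsulfonyl)cyclohex-2-en-1-yl]methoxy}dimethylsilyl)-3,7-dimethylnona-2,6-dien-8-ynoate | COC(=O)/C=C(\C)CC/C=C(\C)C#C[Si](C)(C)OC[C@@]1(C)CCCC(C)=C1S(=O)(=O)c1ccccc1
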